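**Plan**

- Retrosynthesis: the lactone O–C7 bond is cut first, which leaves a ring-B cyclodeca-6,8(17)-dienoic acid. Ring B is then opened at C6=C7 (metathesis), and the dienoate goes back through C7–C8 (cross-coupling) and C8–C17 (ester aldol) to a C8 aldehyde. Cutting C9–C10 (Claisen), C1–CH3 and C1–C2 (enolate alkylation, aldol) leads to (S)-carvone and a C2–C7 alkynyl aldehyde made from geraniol.
- Forward: ring A is carvone. The C2–C7 chain is joined at C1 by aldol, C1 is methylated, the isopropenyl group becomes the C14 acetate, the enone is transposed and a Claisen rearrangement puts C9–C8 on C10. C8 is built into the (Z)-dienoate, metathesis closes the ten-membered ring B, and the butenolide ring is closed last.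
- Stereochemistry: C14 comes from (S)-carvone (retentive Criegee rearrangement) and C5 from Sharpless epoxidation. C2 comes from an anti boron aldol on the enolate face opposite the isopropenyl group, C1 from methylation anti to that group, and C10 from suprafacial Claisen transfer from the C12 carbinol. Alkene geometries come from a chelated enol triflate, the cis ring alkene and anti-addition/syn-elimination.
- Enabling feature: in the cyclodecadienoic acid the C19 carboxyl sits cis to C7 on the tetrasubstituted C8=C17 bond, ring B holds C6=C7 cis and twisted out of the enoate plane, and C5 carries no hydrogen. Attack of the carboxylate oxygen on C7 followed by loss of H7 can therefore only give the (E)-alkylidene butenolide.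

Key step: step 22

Remark: all compounds that contain ring A carry the briarane numbering of the target (C1 quaternary ring-fusion carbon, C2 isovalerate carbinol, C5 tertiary carbinol, C6=C7, C8=C17, C10 ring-fusion CH, C11=C12, C14 acetate carbinol, C19 lactone carbonyl); in carvone the carbonyl carbon becomes C10 and C6 becomes C1.

**Route**

Step 1
Reactants: 1 geraniol
Product: 2 (2S,3S)-2,3-epoxygeraniol
Conditions: Ti(OiPr)4 (5 mol%), L-(+)-diethyl tartrate (7 mol%), t-BuOOH, 4 Å MS, CH2Cl2, −20 °C
Reagents that add atoms: tert-butyl hydroperoxide, CC(C)(C)OO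
Why: Sharpless asymmetric epoxidation of the allylic alcohol, in which the L-(+)-tartrate/titanium complex delivers oxygen to one face of the C2=C3 alkene and so sets the tertiary C–O centre that becomes C5 (S).

Step 2
Reactants: 2 (2S,3S)-2,3-epoxygeraniol
Product: 3 (2R,3S)-1-chloro-2,3-epoxy-3,7-dimethyloct-6-ene
Conditions: PPh3, CCl4, NaHCO3, reflux
Reagents that add atoms: carbon tetrachloride, ClC(Cl)(Cl)Cl
Why: Appel chlorination converts the primary alcohol under neutral conditions that leave the epoxide and both of its stereocentres untouched.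

Step 3
Reactants: 3 (2R,3S)-1-chloro-2,3-epoxy-3,7-dimethyloct-6-ene
Product: 4 (3S)-3,7-dimethyloct-6-en-1-yn-3-ol
Conditions: n-BuLi (3.3 equiv), THF, −78 → −30 °C; aq. NH4Cl
Reagents that add atoms: none
Why: Base-induced double elimination of the 2,3-epoxy chloride (epoxide-opening elimination, then dehydrochlorination of the chloroalkene) gives the terminal alkyne while the tertiary C–O bond, and with it the configuration, is not touched.

Step 4
Reactants: 4 (3S)-3,7-dimethyloct-6-en-1-yn-3-ol
Product: 5 (3S)-3,7-dimethyl-3-(triethylsilyloxy)oct-6-en-1-yne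
Conditions: TESOTf, 2,6-lutidine, CH2Cl2, −78 → 0 °C
Reagents that add atoms: triethylsilyl trifluoromethanesulfonate, CC[Si](CC)(CC)OS(=O)(=O)C(F)(F)F
Why: Silyl ether protection of the hindered tertiary alcohol with the silyl triflate, which is reactive enough for a fully substituted carbinol.

Step 5
Reactants: 5 (3S)-3,7-dimethyl-3-(triethylsilyloxy)oct-6-en-1-yne
Product: 7 (4S)-4-methyl-4-(triethylsilyloxy)hex-5-ynal, via ozonide 6 (not isolated)
Conditions: O3, CH2Cl2, −78 °C (Sudan Red 7B end point); Me2S, −78 °C → rt
Reagents that add atoms: ozone, [O-][O+]=O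
Why: Ozonolysis with reductive work-up cleaves the electron-rich trisubstituted alkene, which reacts far faster with ozone than the terminal alkyne.

Step 6
Reactants: 8 (S)-(+)-carvone; 7 (4S)-4-methyl-4-(triethylsilyloxy)hex-5-ynal
Product: 10 (5S,6S)-6-[(1S,4S)-1-hydroxy-4-methyl-4-(triethylsilyloxy)hex-5-yn-1-yl]-2-methyl-5-(prop-1-en-2-yl)cyclohex-2-en-1-one, via dicyclohexylboron enolate 9 (not isolated)
Conditions: c-Hex2BCl, Et3N, Et2O, −78 → 0 °C; then 7, −78 → −20 °C; MeOH, pH 7 buffer, H2O2, 0 °C
Reagents that add atoms: none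
Why: Boron-mediated aldol addition in which the ring-fixed E(O)-enolate reacts through a closed chair transition state to give the anti adduct and the aldehyde adds to the C1 face opposite the C14 isopropenyl group, which together set C2 as S (C1 is re-set in step 8).

Step 7
Reactants: 10 anti-aldol adduct
Product: 11 trimethylsilyl ether of 10
Conditions: TMSCl, imidazole, DMF, 0 °C
Reagents that add atoms: chlorotrimethylsilane, C[Si](C)(C)Cl
Why: Silyl ether protection of the aldol hydroxyl blocks retro-aldol cleavage in the next step and stays far more acid-labile than the tertiary triethylsilyl ether.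

Step 8
Reactants: 11 trimethylsilyl ether of 10
Product: 14 C1-methylated hydroxy ketone (C1 methyl trans and C2 chain cis to the C14 isopropenyl; 2S 5S), via dilithium enolate-acetylide 12 (not isolated), via methylated trimethylsilyl ether 13 (not isolated)
Conditions: LDA (LiN(iPr)2, 2.2 equiv), THF, −78 °C; MeI, −78 → −30 °C; then 1 M HCl, THF, 0 °C
Reagents that add atoms: iodomethane, CI
Why: Enolate alkylation of a 6-substituted carvone, in which kinetic deprotonation at C1 (one equivalent of base is taken up by the alkyne C–H) and C-methylation on the face opposite the C14 isopropenyl group create the C1 quaternary centre with methyl trans and the C2 chain cis to C14, and the acid work-up cleaves only the secondary trimethylsilyl ether.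

Step 9
Reactants: 14 C1-methylated hydroxy ketone
Product: 15 2-O-isovalerate of 14
Conditions: isovaleryl chloride, pyridine, DMAP (cat.), CH2Cl2, 0 °C → rt
Reagents that add atoms: 3-methylbutanoyl chloride, CC(C)CC(Cl)=O
Why: DMAP-catalysed acylation of the secondary alcohol installs the C2 isovalerate of the target, and with C1 now quaternary the β-acyloxy ketone cannot eliminate.

Step 10
Reactants: 15 2-O-isovalerate of 14
Product: 16 11,12-epoxy ketone (epoxide oxygen trans to the C14 isopropenyl)
Conditions: t-BuOOH, BnMe3N+ OH− (Triton B, cat.), THF, 0 °C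
Reagents that add atoms: tert-butyl hydroperoxide, CC(C)(C)OO
Why: Weitz–Scheffer nucleophilic epoxidation of the enone, in which the peroxide attacks C12 on the face opposite the C14 substituent, places the epoxide oxygen trans to the isopropenyl group and so fixes the later C12 carbinol.

Step 11
Reactants: 16 11,12-epoxy ketone
Product: 18 C14 acetate of the epoxy ketone (terminal alkyne retained), via methoxy hydroperoxide 17 (not isolated)
Conditions: O3, CH2Cl2/MeOH, NaHCO3, −78 °C; then Ac2O, Et3N, DMAP (cat.), CH2Cl2, 0 → 40 °C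
Reagents that add atoms: ozone, [O-][O+]=O; methanol, CO
Why: Ozonolysis of the isopropenyl group in methanol followed by Criegee rearrangement of the acetylated α-methoxy hydroperoxide, in which C14 migrates to oxygen with retention and the methoxycarbenium ion collapses to the acetate, turns the isopropenyl group into the C14 acetate of the target while the less reactive alkyne survives.

Step 12
Reactants: 18 C14 acetate of the epoxy ketone
Product: 19 vinyl epoxy ketone (C6=C7 terminal alkene)
Conditions: H2 (1 atm), Pd/CaCO3 poisoned with Pb(OAc)2, quinoline, EtOAc, rt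
Reagents that add atoms: none
Why: Lindlar semi-hydrogenation reduces the terminal alkyne to the vinyl group and stops there, leaving the epoxy ketone and esters intact.

Step 13
Reactants: 19 vinyl epoxy ketone
Product: 20 C12 allylic alcohol (C10=C11; 12-OH trans to the 14-acetate)
Conditions: N2H4·H2O, AcOH, MeOH, argon, 0 °C → rt
Reagents that add atoms: none
Why: Wharton transposition, in which the epoxy hydrazone fragments with loss of N2 to the C10=C11 alkene and the C12 allylic alcohol, whose C–O bond and configuration come unchanged from the epoxide.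

Step 14
Reactants: 20 C12 allylic alcohol
Product: 22 C8 aldehyde (C10–CH2–CHO with C9 trans to the C2 chain; C11=C12), via allyl vinyl ether 21 (not isolated)
Conditions: Pd(OCOCF3)2 (5 mol%), 4,7-diphenyl-1,10-phenanthroline, n-butyl vinyl ether, Et3N, 75 °C; then xylenes, 150 °C (sealed tube)
Reagents that add atoms: n-butyl vinyl ether, C=COCCCC
Why: Claisen rearrangement of the allyl vinyl ether made by palladium-catalysed vinyl ether exchange, in which the suprafacial [3,3] shift forms C9–C10 on the face of the C12–O bond (trans to the C2 chain), sets C10 and moves the alkene to C11=C12.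

Step 15
Reactants: 23 propanoyl chloride; 24 2-(trimethylsilyl)ethanol
Product: 25 2-(trimethylsilyl)ethyl propanoate
Conditions: pyridine, CH2Cl2, 0 °C
Reagents that add atoms: none
Why: Esterification of the alcohol by acylation with the acid chloride.

Step 16
Reactants: 22 C8 aldehyde; 25 2-(trimethylsilyl)ethyl propanoate
Product: 27 β-hydroxy ester (C8 carbinol and C17 methyl; mixture at C8 and C17), via lithium ester enolate 26 (not isolated)
Conditions: LDA (LiN(iPr)2), THF, −78 °C; then 22, −78 °C; AcOH
Reagents that add atoms: none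
Why: Ester-enolate aldol addition, in which the aldehyde reacts far faster than the hindered acetate and isovalerate at −78 °C, and the two new stereocentres are removed again in steps 17 and 18.

Step 17
Reactants: 27 β-hydroxy ester
Product: 28 β-keto ester
Conditions: Dess–Martin periodinane, NaHCO3, CH2Cl2, rt
Reagents that add atoms: none
Why: Dess–Martin oxidation of the secondary alcohol gives the β-keto ester under buffered conditions that spare the silyl ether, the esters and the alkenes.

Step 18
Reactants: 28 β-keto ester
Product: 29 (Z)-enol triflate (C8–OTf cis to the C19 ester)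
Conditions: Tf2O, LiOTf, Et3N, CH2Cl2, −78 → 0 °C
Reagents that add atoms: trifluoromethanesulfonic anhydride, O=S(=O)(OS(=O)(=O)C(F)(F)F)C(F)(F)F
Why: O-triflation of the lithium-chelated enolate of the β-keto ester gives the (Z)-enol triflate, which fixes the geometry of the future C8=C17 butenolide alkene.

Step 19
Reactants: 29 (Z)-enol triflate
Product: 30 (2Z)-dienoate (C7 vinyl on C8 cis to the C19 ester)
Conditions: Pd(PPh3)4 (5 mol%), LiCl, Bu3SnCH=CH2, THF, 60 °C
Reagents that add atoms: tributyl(vinyl)stannane, C=C[Sn](CCCC)(CCCC)CCCC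
Why: Stille coupling of the enol triflate proceeds with retention at C8 and so places the C7 vinyl group cis to the ester.

Step 20
Reactants: 30 (2Z)-dienoate
Product: 31 hydroxy acid triene (free C19 acid and free C5 hydroxyl)
Conditions: Bu4NF, THF, 0 °C → rt; aq. NH4Cl
Reagents that add atoms: none
Why: Fluoride-induced desilylation removes both silicon groups, the 2-(trimethylsilyl)ethyl ester by fragmentation to ethylene and the carboxylate and the tertiary triethylsilyl ether directly, while the acetate and the isovalerate should remain.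

Step 21
Reactants: 31 hydroxy acid triene
Product: 32 ring-B cyclodeca-6,8(17)-dienoic acid (C6=C7 cis in the ring)
Conditions: second-generation Hoveyda–Grubbs catalyst (10 mol%), toluene (1 mM), 80 °C
Reagents that add atoms: none
Why: Ring-closing metathesis of the two vinyl groups forms ring B at C6=C7, where the cis alkene is expected as the less strained geometry in a cyclodecadiene trans-fused to ring A and the C8=C17 and C11=C12 alkenes are too substituted to react.

Step 22
Reactants: 32 ring-B cyclodeca-6,8(17)-dienoic acid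
Product: 33 CNP0208239.1
Conditions: Pd(OCOCF3)2 (10 mol%), pyridine (40 mol%), Na2CO3, 3 Å MS, O2 (1 atm), toluene, 80 °C
Reagents that add atoms: none
Why: Proposed new method: the palladium carboxylate formed from the C19 acid and divalent palladium binds the cis C6=C7 alkene of ring B, the carboxylate oxygen adds to C7 anti to palladium to form the O–C7 bond and a C6–Pd bond, and because C5 is fully substituted the only β-hydrogen is H7, so syn β-hydride elimination restores C6=C7 as the enol ether and O2 reoxidises the zerovalent palladium. The closest known reaction type is the aerobic Wacker-type oxidative lactonisation of alkenoic acids, together with the palladium-mediated cyclisation of 2,4-dienoic acids to pyranones, neither of which has been shown in the 5-exo mode on a cyclic 2,4-dienoic acid. The butenolide ring closes by 5-exo-trig attack, which is possible because ring B twists the C6=C7 π bond out of the plane of the C8=C17–C19 enoate so that the in-plane carboxylate oxygen meets the C7 p orbital. No stereocentre is formed, and the E geometry of the exocyclic alkene follows from anti addition to the cis ring alkene and syn elimination after a 60° rotation about C6–C7, which keeps C5 and C8 cis in ring B and leaves the lactone oxygen cis to H6. The step needs 5-exo over 6-endo closure, secured because the 6-endo pyranone would be bridged across C6–C8 of the ten-membered ring, β-hydride over β-hydroxide elimination, favoured by chloride-free pyridine-ligated palladium, and chemoselectivity over the hindered trisubstituted C11=C12 alkene.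

**Compound list**

1 | geraniol, (2E)-3,7-dimethylocta-2,6-dien-1-ol | CC(C)=CCC/C(C)=C/CO | starting material
2 | (2S,3S)-2,3-epoxygeraniol | OC[C@@H]1O[C@@]1(C)CCC=C(C)C | intermediate
3 | (2R,3S)-1-chloro-2,3-epoxy-3,7-dimethyloct-6-ene | ClC[C@@H]1O[C@@]1(C)CCC=C(C)C | intermediate
4 | (3S)-3,7-dimethyloct-6-en-1-yn-3-ol | C#C[C@@](C)(O)CCC=C(C)C | intermediate
5 | (3S)-3,7-dimethyl-3-(triethylsilyloxy)oct-6-en-1-yne | C#C[C@@](C)(O[Si](CC)(CC)CC)CCC=C(C)C | intermediate
6 | ozonide of 5 (3-substituted 5,5-dimethyl-1,2,4-trioxolane; ring CH as a mixture) | C#C[C@@](C)(O[Si](CC)(CC)CC)CCC1OOC(C)(C)O1 | intermediate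
7 | (4S)-4-methyl-4-(triethylsilyloxy)hex-5-ynal | C#C[C@@](C)(O[Si](CC)(CC)CC)CCC=O | intermediate
8 | (S)-(+)-carvone | C=C(C)[C@H]1CC=C(C)C(=O)C1 | starting material
9 | dicyclohexylboron C1=C10 enolate of carvone | C=C(C)[C@H]1CC=C(C)C(OB(C2CCCCC2)C2CCCCC2)=C1 | intermediate
10 | anti-aldol adduct, (5S,6S)-6-[(1S,4S)-1-hydroxy-4-methyl-4-(triethylsilyloxy)hex-5-yn-1-yl]-2-methyl-5-(prop-1-en-2-yl)cyclohex-2-en-1-one | C=C(C)[C@H]1CC=C(C)C(=O)[C@@H]1[C@@H](O)CC[C@](C)(O[Si](CC)(CC)CC)C#C | intermediate
11 | trimethylsilyl ether of 10 | C=C(C)[C@H]1CC=C(C)C(=O)[C@@H]1[C@@H](O[Si](C)(C)C)CC[C@](C)(O[Si](CC)(CC)CC)C#C | intermediate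
12 | dilithium enolate-acetylide of 11 | C=C(C)[C@H]1CC=C(C)C([O-])=C1[C@@H](O[Si](C)(C)C)CC[C@](C)(O[Si](CC)(CC)CC)C#[C-].[Li+].[Li+] | intermediate
13 | C1-methylated trimethylsilyl ether (shown as the neutral alkyne) | C=C(C)[C@H]1CC=C(C)C(=O)[C@@]1(C)[C@@H](O[Si](C)(C)C)CC[C@](C)(O[Si](CC)(CC)CC)C#C | intermediate
14 | C1-methylated hydroxy ketone (C1 methyl trans, C2 chain cis to the C14 isopropenyl; 2S,5S) | C=C(C)[C@H]1CC=C(C)C(=O)[C@@]1(C)[C@@H](O)CC[C@](C)(O[Si](CC)(CC)CC)C#C | intermediate
15 | 2-O-isovalerate of 14 | C=C(C)[C@H]1CC=C(C)C(=O)[C@@]1(C)[C@@H](OC(=O)CC(C)C)CC[C@](C)(O[Si](CC)(CC)CC)C#C | intermediate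
16 | 11,12-epoxy ketone (epoxide oxygen trans to the C14 isopropenyl) | C=C(C)[C@H]1C[C@@H]2O[C@]2(C)C(=O)[C@@]1(C)[C@@H](OC(=O)CC(C)C)CC[C@](C)(O[Si](CC)(CC)CC)C#C | intermediate
17 | α-methoxy hydroperoxide from 16 (hydroperoxyketal carbon as a mixture) | COC(C)(OO)[C@H]1C[C@@H]2O[C@]2(C)C(=O)[C@@]1(C)[C@@H](OC(=O)CC(C)C)CC[C@](C)(O[Si](CC)(CC)CC)C#C | intermediate
18 | C14 acetate of the epoxy ketone (terminal alkyne) | CC(=O)O[C@H]1C[C@@H]2O[C@]2(C)C(=O)[C@@]1(C)[C@@H](OC(=O)CC(C)C)CC[C@](C)(O[Si](CC)(CC)CC)C#C | intermediate
19 | vinyl epoxy ketone (C6=C7 terminal alkene) | CC(=O)O[C@H]1C[C@@H]2O[C@]2(C)C(=O)[C@@]1(C)[C@@H](OC(=O)CC(C)C)CC[C@](C)(O[Si](CC)(CC)CC)C=C | intermediate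
20 | C12 allylic alcohol (C10=C11; 12-OH trans to the 14-acetate) | CC(=O)O[C@H]1C[C@H](O)C(C)=C[C@@]1(C)[C@@H](OC(=O)CC(C)C)CC[C@](C)(O[Si](CC)(CC)CC)C=C | intermediate
21 | C12 vinyl ether of 20 | CC(=O)O[C@H]1C[C@H](OC=C)C(C)=C[C@@]1(C)[C@@H](OC(=O)CC(C)C)CC[C@](C)(O[Si](CC)(CC)CC)C=C | intermediate
22 | C8 aldehyde (C10–CH2–CHO, C9 trans to the C2 chain; C11=C12) | CC(=O)O[C@H]1CC=C(C)[C@H](CC=O)[C@@]1(C)[C@@H](OC(=O)CC(C)C)CC[C@](C)(O[Si](CC)(CC)CC)C=C | intermediate
23 | propanoyl chloride | CCC(Cl)=O | starting material
24 | 2-(trimethylsilyl)ethanol | OCC[Si](C)(C)C | starting material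
25 | 2-(trimethylsilyl)ethyl propanoate | CCC(=O)OCC[Si](C)(C)C | intermediate
26 | lithium enolate of 25 (geometry not relevant) | CC=C([O-])OCC[Si](C)(C)C.[Li+] | intermediate
27 | β-hydroxy ester (mixture at C8 and C17) | CC(=O)O[C@H]1CC=C(C)[C@H](CC(O)C(C)C(=O)OCC[Si](C)(C)C)[C@@]1(C)[C@@H](OC(=O)CC(C)C)CC[C@](C)(O[Si](CC)(CC)CC)C=C | intermediate
28 | β-keto ester (C17 as a mixture) | CC(=O)O[C@H]1CC=C(C)[C@H](CC(=O)C(C)C(=O)OCC[Si](C)(C)C)[C@@]1(C)[C@@H](OC(=O)CC(C)C)CC[C@](C)(O[Si](CC)(CC)CC)C=C | intermediate
29 | (Z)-enol triflate (C8–OTf cis to the C19 ester) | CC(=O)O[C@H]1CC=C(C)[C@H](C/C(OS(=O)(=O)C(F)(F)F)=C(\C)C(=O)OCC[Si](C)(C)C)[C@@]1(C)[C@@H](OC(=O)CC(C)C)CC[C@](C)(O[Si](CC)(CC)CC)C=C | intermediate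
30 | (2Z)-dienoate, 2-(trimethylsilyl)ethyl ester (C7 vinyl cis to the ester) | CC(=O)O[C@H]1CC=C(C)[C@H](C/C(C=C)=C(\C)C(=O)OCC[Si](C)(C)C)[C@@]1(C)[C@@H](OC(=O)CC(C)C)CC[C@](C)(O[Si](CC)(CC)CC)C=C | intermediate
31 | hydroxy acid triene | CC(=O)O[C@H]1CC=C(C)[C@H](C/C(C=C)=C(\C)C(=O)O)[C@@]1(C)[C@@H](OC(=O)CC(C)C)CC[C@](C)(O)C=C | intermediate
32 | ring-B cyclodeca-6,8(17)-dienoic acid (C6=C7 cis; C19 acid cis to C7) | CC(=O)O[C@H]1CC=C(C)[C@@H]2C/C(=C(\C)C(=O)O)/C=C\[C@@](C)(O)CC[C@H](OC(=O)CC(C)C)[C@@]12C | intermediate
33 | CNP0208239.1, (1S,2S,5S,10S,14S; briarane numbering) 14-acetoxy-5-hydroxy-2-isovaleryloxy (6E)-alkylidene butenolide | CC(=O)O[C@H]1CC=C(C)[C@@H]2CC3=C(C)C(=O)O/C3=C/[C@@](C)(O)CC[C@H](OC(=O)CC(C)C)[C@@]12C | target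

**Summary and risks**

Total step count: 22. Longest linear sequence: 21 steps (steps 1–14 and 16–22, geraniol to the target; step 15 is a side branch).

Steps most likely to fail:

1. Step 22 (proposed new method). The C6–Pd intermediate may lose hydroxide from C5 instead of hydride from C7, which gives redox-neutral allylic transposition without oxidation, or the hindered alkene may not undergo oxypalladation at all. The fallback keeps the anti-addition/syn-elimination logic but uses known selenium chemistry. It sets out from 32: PhSeCl and Et3N in CH2Cl2 at −78 °C should give, by 5-exo phenylselenolactonisation across C6=C7, the phenylselenolactone F1. Oxidation with H2O2/pyridine at 0 °C and syn elimination of the selenoxide, which can only take H7 because C5 bears no hydrogen, comes back to the route at 33.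

2. Step 21. Ring closure may lose to intermolecular metathesis (oligomerisation) at the hindered vinyl carbinol, or the ring alkene may form trans.

3. Step 13. Hydrazone formation at the C10 carbonyl, which is flanked by two fully substituted carbons, may be so slow that hydrazinolysis of the acetate and isovalerate takes over. The fallback replaces the hydrazone by a carbon radical. It sets out from 19: NaBH4/CeCl3·7H2O (MeOH, −20 °C; Luche reduction) gives the epoxy alcohol F2. 1,1′-Thiocarbonyldiimidazole/DMAP (toluene, 80 °C) converts it into the imidazole-1-carbothioate F3. Bu3SnH/AIBN (toluene, 80 °C) then generates the C10 radical, which opens the epoxide to the C12 alkoxy radical and, after hydrogen transfer, comes back to the route at 20.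

Further compounds
F1 | step 22 | C6-phenylselanyl butenolide (C6/C7 anti adduct; face of addition not assigned) | CC(=O)O[C@H]1CC=C(C)[C@@H]2CC3=C(C)C(=O)OC3C([Se]c3ccccc3)[C@@](C)(O)CC[C@H](OC(=O)CC(C)C)[C@@]12C
F2 | step 13 | 11,12-epoxy C10 alcohol (C10 configuration not relevant) | CC(=O)O[C@H]1C[C@@H]2O[C@]2(C)C(O)[C@@]1(C)[C@@H](OC(=O)CC(C)C)CC[C@](C)(O[Si](CC)(CC)CC)C=C
F3 | step 13 | C10 O-(imidazole-1-carbothioate) of F2 | CC(=O)O[C@H]1C[C@@H]2O[C@]2(C)C(OC(=S)n2ccnc2)[C@@]1(C)[C@@H](OC(=O)CC(C)C)CC[C@](C)(O[Si](CC)(CC)CC)C=C
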